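**Plan**

- Retrosynthetic cuts, in order: O1–C2 (ring C), the C8–CH2 bond to the lavandulyl group, the C4–C4a aryl ketone bond, the C6–CH2 bond of the hydroxyisopentyl chain, and the C2–C1' bond (aryl opening of a glycidate).
- Enabling feature: C2 is a benzylic CH2 on ring B with the 4'-hydroxyl para to it, so oxidation gives a para-quinone methide at C2. The C8a phenol of ring A sits six atoms away and closes ring C onto it.
- Forward: the ring B Grignard reagent opens methyl (R)-glycidate and the product is taken to a Weinreb amide. Ring A is built from 2-iodoresorcinol by side-chain coupling, C–H borylation/oxidation for the third oxygen and diiodination. Acylation joins the fragments, Negishi coupling adds the lavandulyl group, and ring C closes last.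
- Stereochemistry: C3 is bought with methyl (R)-glycidate, C2 is set trans to C3 in the ring closure, and the side-chain centre comes unchanged from (R)-lavandulol.
- Protecting groups: aryl TIPS ethers on O5, O7 and O2' stay to the end; aryl TBS ethers on O8a and O4' are taken off before the key step; O3 carries TBS and the tertiary oxygen TES.

Key step: step 17

Abbreviations: TBS = tert-butyldimethylsilyl, TIPS = triisopropylsilyl, TES = triethylsilyl; TBSO, TIPSO and TESO are the corresponding silyloxy groups; lavandulyl = 5-methyl-2-(prop-1-en-2-yl)hex-4-en-1-yl.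

Assumption: one equivalent of TBSCl should silylate 4-bromoresorcinol first at the hydroxyl para to bromine, because the other hydroxyl is flanked by the halogen; minor regioisomer and bis-ether would be removed at that stage.

**Route**

Step 1
Reactants: 1 4-bromoresorcinol
Product: 2 2-bromo-5-(TBSO)phenol
Conditions: TBSCl (1.0 equiv), imidazole, THF, −20 → 0 °C
Reagents that add atoms: tert-butyldimethylsilyl chloride, CC(C)(C)[Si](C)(C)Cl
Why: Silyl ether formation under steric control should place the base-labile TBS group on the unhindered hydroxyl, the future O4', which has to be free in the key step.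

Step 2
Reactants: 2 2-bromo-5-(TBSO)phenol
Product: 3 [2-bromo-5-(TBSO)phenoxy]triisopropylsilane
Conditions: TIPSOTf, 2,6-lutidine, CH2Cl2, 0 °C → rt
Reagents that add atoms: triisopropylsilyl triflate, CC(C)[Si](OS(=O)(=O)C(F)(F)F)(C(C)C)C(C)C
Why: Silyl ether formation with the reactive triflate should cap the bromine-flanked phenol (future O2') with the base-robust TIPS group that lasts to the final step.

Step 3
Reactants: 3 [2-bromo-5-(TBSO)phenoxy]triisopropylsilane, 4 methyl (R)-glycidate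
Product: 6 methyl (2R)-3-[4-(TBSO)-2-(TIPSO)phenyl]-2-hydroxypropanoate, via arylmagnesium bromide 5 (not isolated)
Conditions: Mg, LiCl, THF, 40 °C; then CuI (10 mol %), 4, THF, −40 → −20 °C; aq NH4Cl
Reagents that add atoms: none
Why: Copper-catalysed SN2 opening of the terminal epoxide by the aryl Grignard reagent at its CH2 carbon, faster than ester addition at −40 °C, should form the C2–C1' bond and leave the glycidate stereocentre untouched, so that it becomes C3 with R configuration.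

Step 4
Reactants: 6 methyl (2R)-3-[4-(TBSO)-2-(TIPSO)phenyl]-2-hydroxypropanoate
Product: 7 methyl (2R)-2-(TBSO)-3-[4-(TBSO)-2-(TIPSO)phenyl]propanoate
Conditions: TBSCl, imidazole, DMF, rt
Reagents that add atoms: tert-butyldimethylsilyl chloride, CC(C)(C)[Si](C)(C)Cl
Why: Standard silyl ether formation on the secondary α-hydroxy ester protects O3 for the organometallic steps.

Step 5
Reactants: 7 methyl (2R)-2-(TBSO)-3-[4-(TBSO)-2-(TIPSO)phenyl]propanoate
Product: 8 (2R)-2-(TBSO)-3-[4-(TBSO)-2-(TIPSO)phenyl]-N-methoxy-N-methylpropanamide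
Conditions: MeNH(OMe)·HCl, i-PrMgCl, THF, −20 → 0 °C
Reagents that add atoms: N,O-dimethylhydroxylamine hydrochloride, CNOC.Cl
Why: Weinreb amide formation from the ester with the chloromagnesium amide generated in the flask runs at low temperature, where α-silyloxy esters should not epimerise.

Step 6
Reactants: 9 3-methylbutane-1,3-diol
Product: 10 4-iodo-2-methylbutan-2-ol
Conditions: I2, PPh3, imidazole, CH2Cl2, 0 °C
Reagents that add atoms: iodine, II
Why: The Appel reaction converts only the primary hydroxyl, since the tertiary one cannot undergo SN2 displacement under these conditions.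

Step 7
Reactants: 10 4-iodo-2-methylbutan-2-ol
Product: 11 triethyl[(4-iodo-2-methylbutan-2-yl)oxy]silane
Conditions: TESOTf, 2,6-lutidine, CH2Cl2, −78 → 0 °C
Reagents that add atoms: triethylsilyl triflate, CC[Si](CC)(CC)OS(=O)(=O)C(F)(F)F
Why: Silyl ether formation with a silyl triflate and a hindered base masks the tertiary alcohol, which would otherwise quench the organozinc and organomagnesium reagents used later.

Step 8
Reactants: 12 2-iodoresorcinol
Product: 13 2-iodo-1,3-bis(TIPSO)benzene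
Conditions: TIPSOTf (2.3 equiv), 2,6-lutidine, CH2Cl2, 0 °C → rt
Reagents that add atoms: triisopropylsilyl triflate, CC(C)[Si](OS(=O)(=O)C(F)(F)F)(C(C)C)C(C)C
Why: Double silyl ether formation puts the end-stable TIPS groups on the two oxygens that flank the iodine, the future O5 and O7.

Step 9
Reactants: 11 triethyl[(4-iodo-2-methylbutan-2-yl)oxy]silane, 13 2-iodo-1,3-bis(TIPSO)benzene
Product: 15 2-[3-methyl-3-(TESO)butyl]-1,3-bis(TIPSO)benzene, via alkylzinc iodide 14 (not isolated)
Conditions: Zn dust, LiCl, THF, 40 °C; then 13, Pd(OAc)2 (2 mol %), SPhos (4 mol %), THF, 50 °C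
Reagents that add atoms: none
Why: Negishi coupling of a primary alkylzinc iodide with a di-ortho-substituted aryl iodide under a dialkylbiarylphosphine–palladium catalyst should attach the side chain at the carbon between the two oxygens, the future C6.

Step 10
Reactants: 15 2-[3-methyl-3-(TESO)butyl]-1,3-bis(TIPSO)benzene
Product: 17 4-[3-methyl-3-(TESO)butyl]-3,5-bis(TIPSO)phenol, via aryl pinacol boronate 16 (not isolated)
Conditions: [Ir(OMe)(cod)]2 (1.5 mol %), 4,4'-di-tert-butyl-2,2'-bipyridine (3 mol %), B2pin2, THF, 80 °C; then NaBO3·4H2O, THF/H2O, rt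
Reagents that add atoms: sodium perborate (drawn without water of crystallisation), [Na+].[Na+].O[B-]1(O)OO[B-](O)(O)OO1
Why: Iridium-catalysed C–H borylation is sterically controlled and the only ring C–H without an ortho substituent lies meta to both silyloxy groups, so borylation there followed by perborate oxidation in the same flask should deliver the third oxygen (future O8a) as the only free phenol.

Step 11
Reactants: 17 4-[3-methyl-3-(TESO)butyl]-3,5-bis(TIPSO)phenol
Product: 18 2,6-diiodo-4-[3-methyl-3-(TESO)butyl]-3,5-bis(TIPSO)phenol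
Conditions: NIS (2.1 equiv), CH2Cl2, 0 °C, dark
Reagents that add atoms: N-iodosuccinimide, O=C1CCC(=O)N1I
Why: Electrophilic aromatic iodination can only occur at the two remaining ring positions, both ortho to the free phenol, and gives a symmetric diiodide whose C–I carbons are the future C4a and C8.

Step 12
Reactants: 18 2,6-diiodo-4-[3-methyl-3-(TESO)butyl]-3,5-bis(TIPSO)phenol
Product: 19 tert-butyl{2,6-diiodo-4-[3-methyl-3-(TESO)butyl]-3,5-bis(TIPSO)phenoxy}dimethylsilane
Conditions: TBSOTf, 2,6-lutidine, CH2Cl2, 0 °C → rt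
Reagents that add atoms: tert-butyldimethylsilyl triflate, CC(C)(C)[Si](C)(C)OS(=O)(=O)C(F)(F)F
Why: Silyl ether formation masks the acidic phenol for the organometallic steps as an aryl TBS ether, which mild base cleaves far faster than the aryl TIPS ethers.

Step 13
Reactants: 19 tert-butyl{2,6-diiodo-4-[3-methyl-3-(TESO)butyl]-3,5-bis(TIPSO)phenoxy}dimethylsilane, 8 (2R)-2-(TBSO)-3-[4-(TBSO)-2-(TIPSO)phenyl]-N-methoxy-N-methylpropanamide
Product: 21 (2R)-2-(TBSO)-1-{2-(TBSO)-3-iodo-5-[3-methyl-3-(TESO)butyl]-4,6-bis(TIPSO)phenyl}-3-[4-(TBSO)-2-(TIPSO)phenyl]propan-1-one, via arylmagnesium chloride 20 (not isolated)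
Conditions: i-PrMgCl·LiCl (1.05 equiv), THF, −40 → −20 °C; then 8, −20 °C → rt; aq NH4Cl
Reagents that add atoms: none
Why: Iodine–magnesium exchange should occur only once on the symmetric diiodide (the arylmagnesium formed is too electron-rich for a second exchange and, unlike an aryllithium, should not draw the ortho silyl group onto carbon), and the Weinreb ketone synthesis stops at the ketone through its chelated tetrahedral intermediate.

Step 14
Reactants: 22 (R)-lavandulol
Product: 23 (R)-lavandulyl iodide [(3R)-3-(iodomethyl)-2,6-dimethylhepta-1,5-diene]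
Conditions: I2, PPh3, imidazole, CH2Cl2, 0 °C → rt
Reagents that add atoms: iodine, II
Why: The Appel reaction displaces the primary hydroxyl by SN2 and does not touch the neighbouring allylic stereocentre.

Step 15
Reactants: 23 (R)-lavandulyl iodide, 21 (2R)-2-(TBSO)-1-{2-(TBSO)-3-iodo-5-[3-methyl-3-(TESO)butyl]-4,6-bis(TIPSO)phenyl}-3-[4-(TBSO)-2-(TIPSO)phenyl]propan-1-one
Product: 26 (2R)-2-(TBSO)-1-{2-(TBSO)-3-[(2S)-lavandulyl]-5-[3-methyl-3-(TESO)butyl]-4,6-bis(TIPSO)phenyl}-3-[4-(TBSO)-2-(TIPSO)phenyl]propan-1-one, via lavandulyllithium 24 (not isolated), via lavandulylzinc chloride 25 (not isolated)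
Conditions: 23, t-BuLi (2.05 equiv), Et2O/pentane, −78 °C; ZnCl2, THF, −78 → 0 °C; then 21, Pd(OAc)2 (5 mol %), SPhos (10 mol %), THF, 50 °C
Reagents that add atoms: none
Why: Negishi coupling after a polar iodine–lithium exchange at −78 °C (which avoids radical rearrangement of the homoallyl skeleton) and transmetalation to zinc should install the lavandulyl group at C8 with its stereocentre, β to the metal, unchanged (the descriptor becomes S only through the priority change), while ketone and silyl ethers tolerate the organozinc.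

Step 16
Reactants: 26 (2R)-2-(TBSO)-1-{2-(TBSO)-3-[(2S)-lavandulyl]-5-[3-methyl-3-(TESO)butyl]-4,6-bis(TIPSO)phenyl}-3-[4-(TBSO)-2-(TIPSO)phenyl]propan-1-one
Product: 27 (2R)-2-(TBSO)-1-{2-hydroxy-3-[(2S)-lavandulyl]-5-[3-methyl-3-(TESO)butyl]-4,6-bis(TIPSO)phenyl}-3-[4-hydroxy-2-(TIPSO)phenyl]propan-1-one
Conditions: K2CO3 (2.2 equiv), MeOH/THF (2:1), 0 °C; pH 7 buffer
Reagents that add atoms: none
Why: Selective desilylation by base-mediated methanolysis should free only the C8a and 4' phenols, because aryl TBS ethers are cleaved much faster than aryl TIPS ethers and alkyl silyl ethers are inert, and the C8a phenoxide formed lowers the acidity of C3–H against epimerisation.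

Step 17
Reactants: 27 (2R)-2-(TBSO)-1-{2-hydroxy-3-[(2S)-lavandulyl]-5-[3-methyl-3-(TESO)butyl]-4,6-bis(TIPSO)phenyl}-3-[4-hydroxy-2-(TIPSO)phenyl]propan-1-one
Product: 29 (2R,3R)-3-(TBSO)-2-[4-hydroxy-2-(TIPSO)phenyl]-8-[(2S)-lavandulyl]-6-[3-methyl-3-(TESO)butyl]-5,7-bis(TIPSO)chroman-4-one, via para-quinone methide 28 (not isolated)
Conditions: DDQ (1.05 equiv), CH2Cl2, 0 °C → rt
Reagents that add atoms: none
Why: DDQ removes two electrons and a proton from the 4'-hydroxybenzyl unit of ring B, whose C2 methylene is activated by the para hydroxyl and the ortho silyloxy group, and the para-quinone methide 28 is captured at its exocyclic carbon C2 by the C8a phenol in an intramolecular oxa-1,6-addition that restores aromatic ring B. The closest known reaction type is the DDQ-mediated oxidative cyclisation of 2'-hydroxydihydrochalcones to flavanones through para-quinone methides. Ring C closes in the 6-exo-trig mode, O1 adding to the exocyclic C2=C1' bond. The new stereocentre C2 is controlled by C3: in a chair-like transition state the C3 silyloxy group and the quinone methide unit are both pseudo-equatorial, which gives the 2,3-trans (2R,3R) isomer, also the more stable one. The step needs oxidation of ring B in preference to ring A and the alkenes, which is secured because 4'-OH is the only free phenol para to a benzylic C–H while the ring A phenol is hydrogen-bonded to the ketone and acyl-deactivated. It also needs ring closure to outrun tautomerisation of 28 to an enol that would erase C3 and to avoid a second oxidation to the flavonol, which the pre-organised phenol and the use of only 1.05 equiv of oxidant at 0 °C should secure.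

Step 18
Reactants: 29 (2R,3R)-3-(TBSO)-2-[4-hydroxy-2-(TIPSO)phenyl]-8-[(2S)-lavandulyl]-6-[3-methyl-3-(TESO)butyl]-5,7-bis(TIPSO)chroman-4-one
Product: 30 (2R,3R)-2-(2,4-dihydroxyphenyl)-3,5,7-trihydroxy-6-(3-hydroxy-3-methylbutyl)-8-[(2S)-lavandulyl]chroman-4-one (target)
Conditions: TBAF (12 equiv), AcOH (12 equiv), THF, 0 → 35 °C
Reagents that add atoms: none
Why: Global desilylation with fluoride removes the three aryl TIPS ethers, the secondary TBS ether and the tertiary TES ether, and the acetic acid buffer keeps the medium from becoming basic enough to open ring C or epimerise C2.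

**Compound list**

1 | 4-bromoresorcinol | Oc1ccc(Br)c(O)c1 | starting material
2 | 2-bromo-5-(TBSO)phenol | Oc1cc(O[Si](C)(C)C(C)(C)C)ccc1Br | intermediate
3 | [2-bromo-5-(TBSO)phenoxy]triisopropylsilane | CC(C)[Si](Oc1cc(O[Si](C)(C)C(C)(C)C)ccc1Br)(C(C)C)C(C)C | intermediate
4 | methyl (R)-glycidate | COC(=O)[C@H]1CO1 | starting material
5 | [4-(TBSO)-2-(TIPSO)phenyl]magnesium bromide | CC(C)[Si](Oc1cc(O[Si](C)(C)C(C)(C)C)ccc1[Mg]Br)(C(C)C)C(C)C | intermediate (not isolated)
6 | methyl (2R)-3-[4-(TBSO)-2-(TIPSO)phenyl]-2-hydroxypropanoate | COC(=O)[C@H](O)Cc1ccc(O[Si](C)(C)C(C)(C)C)cc1O[Si](C(C)C)(C(C)C)C(C)C | intermediate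
7 | methyl (2R)-2-(TBSO)-3-[4-(TBSO)-2-(TIPSO)phenyl]propanoate | COC(=O)[C@H](O[Si](C)(C)C(C)(C)C)Cc1ccc(O[Si](C)(C)C(C)(C)C)cc1O[Si](C(C)C)(C(C)C)C(C)C | intermediate
8 | (2R)-2-(TBSO)-3-[4-(TBSO)-2-(TIPSO)phenyl]-N-methoxy-N-methylpropanamide | CON(C)C(=O)[C@H](O[Si](C)(C)C(C)(C)C)Cc1ccc(O[Si](C)(C)C(C)(C)C)cc1O[Si](C(C)C)(C(C)C)C(C)C | intermediate
9 | 3-methylbutane-1,3-diol | CC(C)(O)CCO | starting material
10 | 4-iodo-2-methylbutan-2-ol | CC(C)(O)CCI | intermediate
11 | triethyl[(4-iodo-2-methylbutan-2-yl)oxy]silane | CC[Si](CC)(CC)OC(C)(C)CCI | intermediate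
12 | 2-iodoresorcinol | Oc1cccc(O)c1I | starting material
13 | 2-iodo-1,3-bis(TIPSO)benzene | CC(C)[Si](Oc1cccc(O[Si](C(C)C)(C(C)C)C(C)C)c1I)(C(C)C)C(C)C | intermediate
14 | [3-methyl-3-(TESO)butyl]zinc iodide | CC[Si](CC)(CC)OC(C)(C)CC[Zn]I | intermediate (not isolated)
15 | 2-[3-methyl-3-(TESO)butyl]-1,3-bis(TIPSO)benzene | CC[Si](CC)(CC)OC(C)(C)CCc1c(O[Si](C(C)C)(C(C)C)C(C)C)cccc1O[Si](C(C)C)(C(C)C)C(C)C | intermediate
16 | 2-{4-[3-methyl-3-(TESO)butyl]-3,5-bis(TIPSO)phenyl}-4,4,5,5-tetramethyl-1,3,2-dioxaborolane | CC[Si](CC)(CC)OC(C)(C)CCc1c(O[Si](C(C)C)(C(C)C)C(C)C)cc(B2OC(C)(C)C(C)(C)O2)cc1O[Si](C(C)C)(C(C)C)C(C)C | intermediate (not isolated)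
17 | 4-[3-methyl-3-(TESO)butyl]-3,5-bis(TIPSO)phenol | CC[Si](CC)(CC)OC(C)(C)CCc1c(O[Si](C(C)C)(C(C)C)C(C)C)cc(O)cc1O[Si](C(C)C)(C(C)C)C(C)C | intermediate
18 | 2,6-diiodo-4-[3-methyl-3-(TESO)butyl]-3,5-bis(TIPSO)phenol | CC[Si](CC)(CC)OC(C)(C)CCc1c(O[Si](C(C)C)(C(C)C)C(C)C)c(I)c(O)c(I)c1O[Si](C(C)C)(C(C)C)C(C)C | intermediate
19 | tert-butyl{2,6-diiodo-4-[3-methyl-3-(TESO)butyl]-3,5-bis(TIPSO)phenoxy}dimethylsilane | CC[Si](CC)(CC)OC(C)(C)CCc1c(O[Si](C(C)C)(C(C)C)C(C)C)c(I)c(O[Si](C)(C)C(C)(C)C)c(I)c1O[Si](C(C)C)(C(C)C)C(C)C | intermediate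
20 | {2-(TBSO)-3-iodo-5-[3-methyl-3-(TESO)butyl]-4,6-bis(TIPSO)phenyl}magnesium chloride | CC[Si](CC)(CC)OC(C)(C)CCc1c(O[Si](C(C)C)(C(C)C)C(C)C)c(I)c(O[Si](C)(C)C(C)(C)C)c([Mg]Cl)c1O[Si](C(C)C)(C(C)C)C(C)C | intermediate (not isolated)
21 | (2R)-2-(TBSO)-1-{2-(TBSO)-3-iodo-5-[3-methyl-3-(TESO)butyl]-4,6-bis(TIPSO)phenyl}-3-[4-(TBSO)-2-(TIPSO)phenyl]propan-1-one | CC[Si](CC)(CC)OC(C)(C)CCc1c(O[Si](C(C)C)(C(C)C)C(C)C)c(I)c(O[Si](C)(C)C(C)(C)C)c(C(=O)[C@H](O[Si](C)(C)C(C)(C)C)Cc2ccc(O[Si](C)(C)C(C)(C)C)cc2O[Si](C(C)C)(C(C)C)C(C)C)c1O[Si](C(C)C)(C(C)C)C(C)C | intermediate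
22 | (R)-lavandulol | C=C(C)[C@@H](CC=C(C)C)CO | starting material
23 | (R)-lavandulyl iodide | C=C(C)[C@@H](CC=C(C)C)CI | intermediate
24 | (R)-lavandulyllithium | C=C(C)[C@@H](CC=C(C)C)C[Li] | intermediate (not isolated)
25 | (R)-lavandulylzinc chloride | C=C(C)[C@@H](CC=C(C)C)C[Zn]Cl | intermediate (not isolated)
26 | (2R)-2-(TBSO)-1-{2-(TBSO)-3-[(2S)-lavandulyl]-5-[3-methyl-3-(TESO)butyl]-4,6-bis(TIPSO)phenyl}-3-[4-(TBSO)-2-(TIPSO)phenyl]propan-1-one | C=C(C)[C@@H](CC=C(C)C)Cc1c(O[Si](C(C)C)(C(C)C)C(C)C)c(CCC(C)(C)O[Si](CC)(CC)CC)c(O[Si](C(C)C)(C(C)C)C(C)C)c(C(=O)[C@H](O[Si](C)(C)C(C)(C)C)Cc2ccc(O[Si](C)(C)C(C)(C)C)cc2O[Si](C(C)C)(C(C)C)C(C)C)c1O[Si](C)(C)C(C)(C)C | intermediate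
27 | (2R)-2-(TBSO)-1-{2-hydroxy-3-[(2S)-lavandulyl]-5-[3-methyl-3-(TESO)butyl]-4,6-bis(TIPSO)phenyl}-3-[4-hydroxy-2-(TIPSO)phenyl]propan-1-one | C=C(C)[C@@H](CC=C(C)C)Cc1c(O[Si](C(C)C)(C(C)C)C(C)C)c(CCC(C)(C)O[Si](CC)(CC)CC)c(O[Si](C(C)C)(C(C)C)C(C)C)c(C(=O)[C@H](O[Si](C)(C)C(C)(C)C)Cc2ccc(O)cc2O[Si](C(C)C)(C(C)C)C(C)C)c1O | intermediate (key-step precursor)
28 | para-quinone methide of 27 (4-oxocyclohexa-2,5-dien-1-ylidene at C2) | C=C(C)[C@@H](CC=C(C)C)Cc1c(O[Si](C(C)C)(C(C)C)C(C)C)c(CCC(C)(C)O[Si](CC)(CC)CC)c(O[Si](C(C)C)(C(C)C)C(C)C)c(C(=O)[C@H](O[Si](C)(C)C(C)(C)C)C=C2C=CC(=O)C=C2O[Si](C(C)C)(C(C)C)C(C)C)c1O | intermediate (not isolated)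
29 | (2R,3R)-3-(TBSO)-2-[4-hydroxy-2-(TIPSO)phenyl]-8-[(2S)-lavandulyl]-6-[3-methyl-3-(TESO)butyl]-5,7-bis(TIPSO)chroman-4-one | C=C(C)[C@@H](CC=C(C)C)Cc1c(O[Si](C(C)C)(C(C)C)C(C)C)c(CCC(C)(C)O[Si](CC)(CC)CC)c(O[Si](C(C)C)(C(C)C)C(C)C)c2c1O[C@H](c1ccc(O)cc1O[Si](C(C)C)(C(C)C)C(C)C)[C@@H](O[Si](C)(C)C(C)(C)C)C2=O | intermediate (key-step product)
30 | (2R,3R)-2-(2,4-dihydroxyphenyl)-3,5,7-trihydroxy-6-(3-hydroxy-3-methylbutyl)-8-[(2S)-lavandulyl]chroman-4-one | C=C(C)[C@@H](CC=C(C)C)Cc1c(O)c(CCC(C)(C)O)c(O)c2c1O[C@H](c1ccc(O)cc1O)[C@@H](O)C2=O | target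

**Step count and risks**

Total step count: 18. Longest linear sequence: 11 steps (from 9 through steps 6, 7, 9, 10, 11, 12, 13, 15, 16, 17 and 18 to 30).

Steps most likely to fail:

1. Step 17. The quinone methide may tautomerise toward an enol of the 1,2-diketone before the phenol adds, which erases C3. The product may also be oxidised a second time at C2 toward the flavonol, or the oxidant may attack the electron-rich alkenes. The fallback separates oxidation from ring closure. It sets out from 27, which would be oxidised with DDQ in CH2Cl2/MeOH so that the solvent traps the quinone methide at once as (2R)-2-(TBSO)-1-{2-hydroxy-3-[(2S)-lavandulyl]-5-[3-methyl-3-(TESO)butyl]-4,6-bis(TIPSO)phenyl}-3-[4-hydroxy-2-(TIPSO)phenyl]-3-methoxypropan-1-one F1 (both epimers at the methoxy carbon). With no oxidant left, F1 would be ionised with pyridinium p-toluenesulfonate in CH2Cl2. The para-hydroxybenzyl ether re-forms the same electrophile slowly and reversibly, and the C8a phenol closes ring C under equilibrating conditions that favour the trans isomer. The sequence comes back to the route at 29.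

2. Step 13. The crowded arylmagnesium may add too slowly to the crowded amide, so that proton quench to the de-iodinated arene or transfer of the C8a silyl group to the tetrahedral alkoxide takes over. The fallback uses a more reactive electrophile and a later oxidation. It sets out from 7, which would be reduced with DIBAL-H in CH2Cl2 at −78 °C to (2R)-2-(TBSO)-3-[4-(TBSO)-2-(TIPSO)phenyl]propanal F2. Addition of the Grignard reagent 20 (made from 19 as in step 13) at −40 °C with a cold quench should give (2R)-2-(TBSO)-1-{2-(TBSO)-3-iodo-5-[3-methyl-3-(TESO)butyl]-4,6-bis(TIPSO)phenyl}-3-[4-(TBSO)-2-(TIPSO)phenyl]propan-1-ol F3 (both carbinol epimers). Oxidation with Dess–Martin periodinane and NaHCO3 in CH2Cl2 comes back to the route at 21.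

3. Step 15. Oxidative addition into the C–I bond, which lies between two silyloxy groups on the acylated, hexasubstituted ring, may be slow. Reduction of the iodide, β-hydride elimination of the alkylpalladium species or epimerisation at C3 during prolonged heating would then compete. The fallback moves the coupling ahead of the acylation. It sets out from 19, used in twofold excess with recovery, which would be coupled once with the zinc reagent 25 under the same palladium/SPhos catalysis to give tert-butyl{2-iodo-6-[(2S)-lavandulyl]-4-[3-methyl-3-(TESO)butyl]-3,5-bis(TIPSO)phenoxy}dimethylsilane F4. Iodine–magnesium exchange with i-PrMgCl·LiCl would then give {2-(TBSO)-3-[(2S)-lavandulyl]-5-[3-methyl-3-(TESO)butyl]-4,6-bis(TIPSO)phenyl}magnesium chloride F5. Its acylation with the Weinreb amide 8 comes back to the route at 26, so that the ketone and its stereocentre never meet the coupling conditions.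

**Further compounds**

F1 | step 17 | (2R)-2-(TBSO)-1-{2-hydroxy-3-[(2S)-lavandulyl]-5-[3-methyl-3-(TESO)butyl]-4,6-bis(TIPSO)phenyl}-3-[4-hydroxy-2-(TIPSO)phenyl]-3-methoxypropan-1-one (epimers at C3 of the propanone) | C=C(C)[C@@H](CC=C(C)C)Cc1c(O[Si](C(C)C)(C(C)C)C(C)C)c(CCC(C)(C)O[Si](CC)(CC)CC)c(O[Si](C(C)C)(C(C)C)C(C)C)c(C(=O)[C@H](O[Si](C)(C)C(C)(C)C)C(OC)c2ccc(O)cc2O[Si](C(C)C)(C(C)C)C(C)C)c1O
F2 | step 13 | (2R)-2-(TBSO)-3-[4-(TBSO)-2-(TIPSO)phenyl]propanal | O=C[C@H](O[Si](C)(C)C(C)(C)C)Cc1ccc(O[Si](C)(C)C(C)(C)C)cc1O[Si](C(C)C)(C(C)C)C(C)C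
F3 | step 13 | (2R)-2-(TBSO)-1-{2-(TBSO)-3-iodo-5-[3-methyl-3-(TESO)butyl]-4,6-bis(TIPSO)phenyl}-3-[4-(TBSO)-2-(TIPSO)phenyl]propan-1-ol (epimers at C1) | CC[Si](CC)(CC)OC(C)(C)CCc1c(O[Si](C(C)C)(C(C)C)C(C)C)c(I)c(O[Si](C)(C)C(C)(C)C)c(C(O)[C@H](O[Si](C)(C)C(C)(C)C)Cc2ccc(O[Si](C)(C)C(C)(C)C)cc2O[Si](C(C)C)(C(C)C)C(C)C)c1O[Si](C(C)C)(C(C)C)C(C)C
F4 | step 15 | tert-butyl{2-iodo-6-[(2S)-lavandulyl]-4-[3-methyl-3-(TESO)butyl]-3,5-bis(TIPSO)phenoxy}dimethylsilane | C=C(C)[C@@H](CC=C(C)C)Cc1c(O[Si](C(C)C)(C(C)C)C(C)C)c(CCC(C)(C)O[Si](CC)(CC)CC)c(O[Si](C(C)C)(C(C)C)C(C)C)c(I)c1O[Si](C)(C)C(C)(C)C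
F5 | step 15 | {2-(TBSO)-3-[(2S)-lavandulyl]-5-[3-methyl-3-(TESO)butyl]-4,6-bis(TIPSO)phenyl}magnesium chloride | C=C(C)[C@@H](CC=C(C)C)Cc1c(O[Si](C(C)C)(C(C)C)C(C)C)c(CCC(C)(C)O[Si](CC)(CC)CC)c(O[Si](C(C)C)(C(C)C)C(C)C)c([Mg]Cl)c1O[Si](C)(C)C(C)(C)C
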